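## The problem

The target (26) is a linear pentamer: five six-membered carbocycles joined by four CH2 bridges, with a mirror plane through ring C. Rings B, C and D are butyrylphloroglucinols in which every ring carbon is substituted, carbon substituents and hydroxyls alternating. Rings A and E are their dearomatised relatives, 2-butanoyl-4,4-dimethylcyclohexane-1,3,5-triones drawn as dienols, each with a quaternary C(CH3)2 between two oxygenated carbons. There are no stereocentres, so the control problems are regiochemical: which carbon of each ring carries the acyl group and which the bridge, and how many units are joined, since methylene bridging of polyphenols tends to give statistical oligomers. The bridges are the fragile element: a CH2 between two electron-rich enolised rings is cleaved and re-formed under strong acid or hot base, the free polyphenol oxidises when basic, and the triketone ends are acidic chelators. Late steps must therefore be neutral or mildly acidic, and the nine phenols must be capped while ketene or carbanion chemistry is done. The quaternary carbons are classically made by C-methylation of a polyphenol, which is unselective. The enabling feature is the pattern of rings A and E: read as 6,6-dimethylcyclohexa-2,4-dien-1-ones with oxygen on C1, C3 and C5, the contiguous atoms C4–C5–C6–C1 (CH, C–O, C(CH3)2, C=O) map onto a 3-alkoxy-4,4-dimethylcyclobutenone, and C2–C3 (bridge-bearing carbon and its oxygenated neighbour) onto an oxygenated alkyne that carries the bridge CH2.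

## Retrosynthesis

**26 from 25.** The last cut removes nine O–CH2OCH3 groups. The phenols must be masked through ynolate and ketene chemistry. The methoxymethyl ether goes on with a hard electrophile (O-alkylation only, no dearomatising C-alkylation of the hexasubstituted rings) and comes off in dilute acid, where the bridges hold.

**25 from 23 and 2.** The C–C(O) bond between C4 of rings A and E and the butyryl group is cut. Carrying this acyl group through the annulation would need a 2-acylcyclobutenone, which opens to an acylketene with different cycloaddition behaviour. It is therefore added afterwards to the only unsubstituted ring carbon flanked by two carbonyls. The forward reaction must put two acyl groups on carbon in a molecule with several enol oxygens; O-acylation followed by acyl migration under thermodynamic control does this.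

**23 from 22.** Only heteroatom bonds are cut: two O–Si and two O–ethyl enol ether bonds. The forward hydrolysis must leave the aryl acetals untouched.

**22 from 14 and two molecules of 18 (key disconnection).** In each end ring the bonds C1–C2, C3–C4 and C1–C6 are cut. 18 supplies C4, C5, C6 and C1 with the gem-dimethyl carbon already quaternary, and each siloxyalkyne of 14 supplies C2 and C3 with the bridge attached. The neighbouring cut, through the outer CH2 bridges to preformed dimethyl triketone rings, returns to polyphenol methylation and statistical bridging. Here two rings, four new C–C bonds and both quaternary carbons come from one neutral thermal step on a symmetric trimer. The forward reaction must join ketene and alkyne in one orientation, twice.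

**18 from 15 and 16.** The two bonds made by ketene–alkyne [2+2] cycloaddition are cut, through dimethylketene 17. Both partners are commercial and the gem-dimethyl group comes from the isobutyryl unit.

**14 from 11.** The two C(sp)–O bonds are cut: each terminal alkyne is oxidised at carbon as its acetylide and the ynolate is silylated on oxygen. An ester-homologation entry from arylacetic esters was set aside. Their α-protons are more acidic than those of the butyryl ketones, so a base that shields the ketones as enolates would also enolise the ester that is meant to be attacked. With terminal alkynes, full deprotonation of ketones and alkynes is exactly what is wanted.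

**11 from 10, and 10 from 9.** The alkyne is traced to an aldehyde by one-carbon homologation, and the aldehyde to an allyl group by cleavage of the C=C bond. Allyl is the arm at the free-phenol stage because a propargyl group ortho to a phenol would cyclise onto it, whereas allyl survives bridging and protection.

**9 from 8, and 8 from 7.** Nine O–C bonds are cut in two groups. In each ring the butyryl carbonyl holds one ortho-hydroxyl in a strong hydrogen bond, so the three chelated hydroxyls are disconnected first (forward: last, as phenoxides) and the six free ones second (forward: first, under a weak amine base). Protection follows bridging because the bridging chemistry needs free ortho-hydroxyls.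

**7 from 5 and two molecules of 4.** The two inner bridges are cut on the ring B and ring D side, through 6. Ring C carries both electrophilic carbons as aminomethyl groups and each unit of 4 has one open ring position, so only the B–C–D trimer can form. Condensing 3 and 4 with a one-carbon aldehyde would give mixtures.

**5 from 3, 4 from 3, 3 from 1 and 2.** Two aminomethyl groups, one allyl group and one butyryl group are cut from ring carbon. All three forward reactions are electrophilic substitutions of a phloroglucinol.

## Roads not taken

**Alternative 1:** The key step would give the trimer core A1, in which ring C is complete and rings B and D are protected but not yet butyrylated. The cut breaks both bonds to the ring C carbon between the two bridges and unfolds ring C into the acyclic 2-acyl-1,3-diketone A2. Forward, triply deprotonated A2 is C-acylated by a carbonate ester at one outer methylene, and the other outer methylene closes onto the new ester. Its merit is that the most crowded ring and both inner bridges come from one cascade, with no chance of over-bridging; in that respect it is cleaner than any aminomethyl coupling. Its weak points lie after the key step. Rings B and D of A1 each have two equivalent open positions and no acyl group, so they must be desymmetrised. The trianion can be acylated on oxygen. The end rings with their quaternary carbons and the outer bridges are not addressed. The chosen plan reaches its BCD core in two steps from 3 with partners that allow one product only, and spends its key step on the part that alternative 1 leaves open.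

**Alternative 2:** The key step would give the protected BCD trimer A3 by two cross-couplings of the ring C dibromide A4 with the benzylic zinc reagent A5, catalysed by a zerovalent palladium complex such as Pd(PPh3)4. The cut is through both ring C–CH2 bonds. Every bridge is defined by the coupling partners, organozinc reagents tolerate the ketones, nothing can scramble under neutral conditions, and A3 already has all three butyryl groups and one open position on each outer ring. On security of the inner bridges this road is as good as or better than the chosen one. Against it, each coupling must form a diarylmethane with four ortho substituents at a bromide flanked by two alkoxy groups, where reduction and homocoupling of the benzylic zinc compete. A4 and A5 each need several steps. A3 then still requires rings A and E to be made by polyphenol methylation and attached by classical bridging after deprotection. The chosen plan sets against this a shorter entry to the core and an end-ring construction that needs no methylation of a polyphenol.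

**Alternative 3:** The key step would give A6 by annulation of two molecules of the cyclobutenone A7 onto the ring C bis(siloxyalkyne) A8, creating rings B and D as aromatic rings. This is the aromatic, best-established form of the same strain-release annulation. Aromatisation makes the last step irreversible, A7 has no cis-methyl group that could divert the vinylketene, A8 carries one ketone only, and the three oxygens of each new ring come out differentiated. On precedent and risk of the annulation itself it is better than the chosen plan. Its weakness is what is left. Each new ring has two open positions to be distinguished for the acyl group and the outer bridge. An aryl ethyl ether must be cleaved under conditions the ketones and acetals resist poorly. The dimethyl end rings and outer bridges are still to be made. The chosen plan accepts the less-tested dienone variant because it delivers the quaternary carbons and outer bridges together, and its enol ethers hydrolyse in dilute acid.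

Key step: step 11

Assumption: the triketone rings are drawn throughout in the dienol tautomer used for the target; the hexakis(methoxymethyl) ether 8 is drawn as one regioisomer with respect to which ortho-hydroxyl of rings B and D stays chelated, all of which converge on 9; the transient species of steps 9 and 11 are drawn with both arms at the same stage; the enol butyrate 24 is drawn as one of several O-acyl regioisomers, all of which converge on 25.

## Route

Step 1
Reactants: 1 phloroglucinol; 2 butyryl chloride
Product: 3 1-(2,4,6-trihydroxyphenyl)butan-1-one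
Conditions: AlCl3 (3.5 equiv), PhNO2–CH2Cl2, 0 → 60 °C; aq. HCl
Reagents that add atoms: none
Why: Friedel–Crafts C-acylation of a highly activated arene; the first acyl group deactivates the ring and chelates two hydroxyls, so acylation should stop at the mono-ketone.

Step 2
Reactants: 3 1-(2,4,6-trihydroxyphenyl)butan-1-one
Product: 4 1-[2,4,6-trihydroxy-3-(prop-2-en-1-yl)phenyl]butan-1-one
Conditions: allyl bromide (0.8 equiv), 1 M aq. KOH, 0 °C → rt; then 1 M HCl
Reagents that add atoms: allyl bromide, C=CCBr
Why: C-allylation of a phloroglucinolate: in water the oxygens are solvated and the soft allyl halide attacks ring carbon; the two open positions of 3 are equivalent, and a deficit of halide with recovery of 3 should limit double allylation.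

Step 3
Reactants: 3 1-(2,4,6-trihydroxyphenyl)butan-1-one
Product: 5 1-{3,5-bis[(dimethylamino)methyl]-2,4,6-trihydroxyphenyl}butan-1-one
Conditions: CH2(NMe2)2 (2.5 equiv), 1,4-dioxane, 20 → 40 °C
Reagents that add atoms: bis(dimethylamino)methane, CN(C)CN(C)C
Why: Mannich aminomethylation of an activated phenol by a preformed aminal; both open ring positions are to be filled, so no selectivity is required.

Step 4
Reactants: 4 1-[2,4,6-trihydroxy-3-(prop-2-en-1-yl)phenyl]butan-1-one; 5 1-{3,5-bis[(dimethylamino)methyl]-2,4,6-trihydroxyphenyl}butan-1-one
Product: 7 nonaphenol BCD trimer bearing two allyl arms, via mono-bridged Mannich base 6 (not isolated)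
Conditions: 4 (2.1 equiv), 1,4-dioxane, 100 °C, N2 sweep
Reagents that add atoms: none
Why: Elimination–addition of phenolic Mannich bases: each ortho-hydroxybenzylamine loses dimethylamine on heating and the resulting quinone-methide-type electrophile is captured by the single open ring carbon of 4; with both electrophilic carbons on ring C and one nucleophilic site per unit of 4, only the B–C–D trimer should form.

Step 5
Reactants: 7 nonaphenol BCD trimer bearing two allyl arms
Product: 8 hexakis(methoxymethyl) ether of 7 in which one ketone-chelated ortho-hydroxyl per ring remains free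
Conditions: MeOCH2Cl (7 equiv), i-Pr2NEt, CH2Cl2, 0 °C → rt
Reagents that add atoms: chloromethyl methyl ether, COCCl
Why: O-alkylation of phenols by an α-chloro ether under a weak amine base; in each ring the para-hydroxyl and one ortho-hydroxyl react, while the last ortho-hydroxyl is locked in the hydrogen bond to the butyryl carbonyl and should stay free, as is usual for 2-hydroxyaryl ketones. The oxocarbenium-like electrophile reacts at oxygen only, so the hexasubstituted rings are not C-alkylated.

Step 6
Reactants: 8 hexakis(methoxymethyl) ether of 7
Product: 9 nonakis(methoxymethyl) ether of 7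
Conditions: NaH (3.3 equiv), THF–DMF (4:1), 0 °C; MeOCH2Cl (3.6 equiv), 0 °C → rt
Reagents that add atoms: chloromethyl methyl ether, COCCl
Why: Williamson-type O-alkylation of sodium phenoxides: irreversible deprotonation breaks the three hydrogen-bond chelates and the phenoxides are capped by the same hard electrophile. A slight excess of hydride at 0 °C takes the phenols long before the butyryl α-positions, and the short cold exposure of rings that each hold a single phenoxide should not allow bridge exchange.

Step 7
Reactants: 9 nonakis(methoxymethyl) ether of 7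
Product: 10 protected trimer bis(aldehyde) in which each arm is CH2CHO
Conditions: OsO4 (cat.), NaIO4, 2,6-lutidine, 1,4-dioxane–H2O (3:1), rt
Reagents that add atoms: sodium periodate, [Na+].[O-]I(=O)(=O)=O (oxygen relayed by catalytic OsO4)
Why: Lemieux–Johnson cleavage of a terminal alkene by dihydroxylation and periodate cleavage; the fully substituted acyl-bearing arenes and the acetals are inert, and 2,6-lutidine suppresses over-oxidation of the arylacetaldehyde.

Step 8
Reactants: 10 protected trimer bis(aldehyde) in which each arm is CH2CHO
Product: 11 protected trimer bis(alkyne) in which each arm is CH2C≡CH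
Conditions: dimethyl (1-diazo-2-oxopropyl)phosphonate (2.6 equiv), K2CO3, MeOH, 0 °C → rt
Reagents that add atoms: dimethyl (1-diazo-2-oxopropyl)phosphonate, COP(=O)(OC)C(=[N+]=[N-])C(C)=O
Why: Seyferth–Gilbert homologation in the Ohira–Bestmann form: methanolysis gives the diazomethylphosphonate anion, which olefinates the aldehyde, loses N2 and rearranges by 1,2-hydrogen shift to the terminal alkyne; the hindered diortho-substituted aryl ketones should not react.

Step 9
Reactants: 11 protected trimer bis(alkyne) in which each arm is CH2C≡CH
Product: 14 protected trimer bis(siloxyalkyne) in which each arm is CH2C≡C–OSi(i-Pr)3, via pentalithio tris(enolate) bis(acetylide) 12 (not isolated), via pentalithio tris(enolate) bis(ynolate) 13 (not isolated)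
Conditions: LiN(i-Pr)2 (5.2 equiv), THF, −78 °C; t-BuOOLi (from t-BuOOH and LiN(SiMe3)2), −78 → 0 °C; i-Pr3SiCl, −78 → 0 °C; aq. NH4Cl
Reagents that add atoms: tert-butyl hydroperoxide, CC(C)(C)OO; chlorotriisopropylsilane, CC(C)[Si](Cl)(C(C)C)C(C)C
Why: Oxidation of lithium acetylides to ynolates by a lithium alkyl peroxide (oxenoid oxygen transfer) followed by O-silylation of the ynolate with a bulky chlorosilane; the amide base first turns the three butyryl ketones into hindered lithium enolates, which shields them from nucleophiles, and they should return as ketones on aqueous work-up.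

Step 10
Reactants: 15 isobutyryl chloride; 16 ethoxyacetylene
Product: 18 3-ethoxy-4,4-dimethylcyclobut-2-en-1-one, via dimethylketene 17 (not isolated)
Conditions: Et3N, Et2O, slow addition of 15, 0 °C → reflux
Reagents that add atoms: none
Why: Dehydrochlorination gives the ketene, which undergoes [2+2] cycloaddition with the ynol ether; the alkyne carbon remote from oxygen bonds to the ketene carbonyl carbon, so the ethoxy group ends at C3 and the gem-dimethyl carbon at C4.

Step 11
Reactants: 14 protected trimer bis(siloxyalkyne) in which each arm is CH2C≡C–OSi(i-Pr)3; 18 3-ethoxy-4,4-dimethylcyclobut-2-en-1-one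
Product: 22 protected pentamer with rings A and E as 5-ethoxy-6,6-dimethyl-3-(triisopropylsiloxy)cyclohexa-2,4-dien-1-ones joined at C2, via vinylketene 19 (not isolated), via bis(vinylcyclobutenone) adduct 20 (not isolated), via bis(dienylketene) 21 (not isolated)
Conditions: 18 (3 equiv), PhMe (degassed), 80 °C then 110 °C, sealed tube
Reagents that add atoms: none
Why: Heating opens 18 by four-electron conrotatory ring opening to vinylketene 19, whose ketene C=C adds to each electron-rich siloxyalkyne of 14 in a [2+2] cycloaddition to give the 4-vinylcyclobutenone 20; a second four-electron opening gives dienylketene 21, and a six-electron disrotatory electrocyclisation joins the ketene carbon to the dimethyl-substituted diene terminus. The closest known reaction type is the Danheiser benzannulation of cyclobutenones with siloxyalkynes, in the variant where a 4,4-disubstituted cyclobutenone cannot tautomerise to a phenol and the product stays a 6,6-disubstituted cyclohexa-2,4-dienone. Rings A and E each close by this 6π electrocyclisation (bond C1–C6), the bonds C1–C2 and C3–C4 having been made in the [2+2] event. No stereocentre is created; the CH stereocentre of 20 is lost on ring opening. The selectivity needed is regiochemical: the alkyne carbon β to oxygen, which bears the CH2 arm, is the nucleophilic terminus and bonds to the ketene carbonyl carbon, so the bridge ends next to the ring carbonyl and the oxygens fall on C1, C3 and C5. Only the dienylketene with the ethoxyvinyl group turned inward can cyclise; the ring openings are reversible, so the unproductive isomer should return to 20 and be funnelled through. The nine acetal ethers and three hindered aryl ketones are inert under neutral thermal conditions, and the two arms are remote and react independently.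

Step 12
Reactants: 22 protected pentamer with rings A and E as ethoxy siloxy dienones
Product: 23 protected pentamer with rings A and E as 3,5-dihydroxy-4,4-dimethylcyclohexa-2,5-dien-1-ones joined at C2
Conditions: 1 M aq. HCl–THF (1:3), 0 °C → rt, stopped when the mono-ethyl ether is consumed
Reagents that add atoms: water, O
Why: Enol ether hydrolysis: both groups are vinylogous esters of a non-aromatic ring, so O-protonation gives a trioxygenated pentadienyl cation that takes up water at the ethoxy carbon and loses ethanol while silicon leaves as silanol; formaldehyde-type aryl acetals should react more slowly in dilute aqueous acid.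

Step 13
Reactants: 23 protected pentamer with rings A and E as dihydroxy dienones; 2 butyryl chloride
Product: 25 protected pentamer with both end rings C-butyrylated, via bis(enol butyrate) 24 (not isolated)
Conditions: 2 (2.2 equiv), Et3N, CH2Cl2, 0 °C; then DMAP (0.3 equiv), rt → 40 °C; dilute acid wash
Reagents that add atoms: none
Why: O-acylation of the enolised trione followed by DMAP-mediated O→C acyl migration, as used for 2-acylcyclohexane-1,3-diones; only the unsubstituted ring carbon between two carbonyls can hold the acyl group as a chelated β-triketone, so O-acyl isomers and any acylation at the bridge-bearing carbon should funnel to 25.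

Step 14
Reactants: 25 protected pentamer with both end rings C-butyrylated
Product: 26 target pentamer CNP0188003.0
Conditions: 3 M HCl in MeOH–THF (1:1), 20 → 40 °C
Reagents that add atoms: none
Why: Acid-catalysed cleavage of the nine methoxymethyl acetals, with methanol taking up the formaldehyde unit as dimethoxymethane; the phenols reappear chelated to the flanking ketones, and the mild acid should not cleave the methylene bridges.

## Compound list

1 | phloroglucinol (benzene-1,3,5-triol) | Oc1cc(O)cc(O)c1 | starting material
2 | butyryl chloride | CCCC(=O)Cl | starting material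
3 | 1-(2,4,6-trihydroxyphenyl)butan-1-one | CCCC(=O)c1c(O)cc(O)cc1O | intermediate
4 | 1-[2,4,6-trihydroxy-3-(prop-2-en-1-yl)phenyl]butan-1-one | CCCC(=O)c1c(O)cc(O)c(CC=C)c1O | intermediate
5 | 1-{3,5-bis[(dimethylamino)methyl]-2,4,6-trihydroxyphenyl}butan-1-one | CCCC(=O)c1c(O)c(CN(C)C)c(O)c(CN(C)C)c1O | intermediate
6 | mono-bridged Mannich base: ring C bearing one CH2NMe2 group and one (3-allyl-5-butanoyl-2,4,6-trihydroxyphenyl)methyl group; formed in the flask | CCCC(=O)c1c(O)c(CN(C)C)c(O)c(Cc2c(O)c(CC=C)c(O)c(C(=O)CCC)c2O)c1O | intermediate
7 | 1-{3,5-bis[(3-allyl-5-butanoyl-2,4,6-trihydroxyphenyl)methyl]-2,4,6-trihydroxyphenyl}butan-1-one (nonaphenol BCD trimer with two allyl arms) | CCCC(=O)c1c(O)c(Cc2c(O)c(CC=C)c(O)c(C(=O)CCC)c2O)c(O)c(Cc2c(O)c(CC=C)c(O)c(C(=O)CCC)c2O)c1O | intermediate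
8 | hexakis(methoxymethyl) ether of 7: in each ring the para-oxygen and one ortho-oxygen carry CH2OCH3 and one ortho-hydroxyl stays free, drawn in rings B and D as the hydroxyl between the butyryl group and the bridge | CCCC(=O)c1c(OCOC)c(Cc2c(OCOC)c(CC=C)c(OCOC)c(C(=O)CCC)c2O)c(OCOC)c(Cc2c(OCOC)c(CC=C)c(OCOC)c(C(=O)CCC)c2O)c1O | intermediate
9 | nonakis(methoxymethyl) ether of 7 | CCCC(=O)c1c(OCOC)c(Cc2c(OCOC)c(CC=C)c(OCOC)c(C(=O)CCC)c2OCOC)c(OCOC)c(Cc2c(OCOC)c(CC=C)c(OCOC)c(C(=O)CCC)c2OCOC)c1OCOC | intermediate
10 | protected trimer bis(aldehyde): as 9 with each allyl arm cut to 2-oxoethyl | CCCC(=O)c1c(OCOC)c(Cc2c(OCOC)c(CC=O)c(OCOC)c(C(=O)CCC)c2OCOC)c(OCOC)c(Cc2c(OCOC)c(CC=O)c(OCOC)c(C(=O)CCC)c2OCOC)c1OCOC | intermediate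
11 | protected trimer bis(alkyne): as 9 with each arm prop-2-yn-1-yl | CCCC(=O)c1c(OCOC)c(Cc2c(OCOC)c(CC#C)c(OCOC)c(C(=O)CCC)c2OCOC)c(OCOC)c(Cc2c(OCOC)c(CC#C)c(OCOC)c(C(=O)CCC)c2OCOC)c1OCOC | intermediate
12 | pentalithio tris(enolate) bis(acetylide) of 11, enolates drawn Z; formed in the flask | CC/C=C(\O[Li])c1c(OCOC)c(Cc2c(OCOC)c(CC#C[Li])c(OCOC)c(/C(O[Li])=C/CC)c2OCOC)c(OCOC)c(Cc2c(OCOC)c(CC#C[Li])c(OCOC)c(/C(O[Li])=C/CC)c2OCOC)c1OCOC | intermediate
13 | pentalithio tris(enolate) bis(ynolate), enolates drawn Z; formed in the flask | CC/C=C(\O[Li])c1c(OCOC)c(Cc2c(OCOC)c(CC#CO[Li])c(OCOC)c(/C(O[Li])=C/CC)c2OCOC)c(OCOC)c(Cc2c(OCOC)c(CC#CO[Li])c(OCOC)c(/C(O[Li])=C/CC)c2OCOC)c1OCOC | intermediate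
14 | protected trimer bis(siloxyalkyne): as 9 with each arm 3-(triisopropylsiloxy)prop-2-yn-1-yl | CCCC(=O)c1c(OCOC)c(Cc2c(OCOC)c(CC#CO[Si](C(C)C)(C(C)C)C(C)C)c(OCOC)c(C(=O)CCC)c2OCOC)c(OCOC)c(Cc2c(OCOC)c(CC#CO[Si](C(C)C)(C(C)C)C(C)C)c(OCOC)c(C(=O)CCC)c2OCOC)c1OCOC | intermediate
15 | isobutyryl chloride | CC(C)C(=O)Cl | starting material
16 | ethoxyacetylene | CCOC#C | starting material
17 | dimethylketene; formed in the flask | CC(C)=C=O | intermediate
18 | 3-ethoxy-4,4-dimethylcyclobut-2-en-1-one | CCOC1=CC(=O)C1(C)C | intermediate
19 | 3-ethoxy-4-methylpenta-1,3-dien-1-one (vinylketene); formed in the flask | CCOC(C=C=O)=C(C)C | intermediate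
20 | bis(vinylcyclobutenone) adduct: each arm CH2 on C2 of a 3-(triisopropylsiloxy)-4-(1-ethoxy-2-methylprop-1-enyl)cyclobut-2-en-1-one, either configuration at the two ring CH carbons; formed in the flask | CCCC(=O)c1c(OCOC)c(Cc2c(OCOC)c(CC3=C(O[Si](C(C)C)(C(C)C)C(C)C)C(C(OCC)=C(C)C)C3=O)c(OCOC)c(C(=O)CCC)c2OCOC)c(OCOC)c(Cc2c(OCOC)c(CC3=C(O[Si](C(C)C)(C(C)C)C(C)C)C(C(OCC)=C(C)C)C3=O)c(OCOC)c(C(=O)CCC)c2OCOC)c1OCOC | intermediate
21 | bis(dienylketene): each arm CH2–C(=C=O)–C(OSi(i-Pr)3)=CH–C(OEt)=C(CH3)2 with the ketene-bearing carbon and the ethoxyvinyl group cis; formed in the flask | CCCC(=O)c1c(OCOC)c(Cc2c(OCOC)c(CC(=C=O)/C(O[Si](C(C)C)(C(C)C)C(C)C)=C\C(OCC)=C(C)C)c(OCOC)c(C(=O)CCC)c2OCOC)c(OCOC)c(Cc2c(OCOC)c(CC(=C=O)/C(O[Si](C(C)C)(C(C)C)C(C)C)=C\C(OCC)=C(C)C)c(OCOC)c(C(=O)CCC)c2OCOC)c1OCOC | intermediate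
22 | protected pentamer: each arm [4-ethoxy-5,5-dimethyl-6-oxo-2-(triisopropylsiloxy)cyclohexa-1,3-dien-1-yl]methyl | CCCC(=O)c1c(OCOC)c(Cc2c(OCOC)c(CC3=C(O[Si](C(C)C)(C(C)C)C(C)C)C=C(OCC)C(C)(C)C3=O)c(OCOC)c(C(=O)CCC)c2OCOC)c(OCOC)c(Cc2c(OCOC)c(CC3=C(O[Si](C(C)C)(C(C)C)C(C)C)C=C(OCC)C(C)(C)C3=O)c(OCOC)c(C(=O)CCC)c2OCOC)c1OCOC | intermediate
23 | protected pentamer: each arm (2,4-dihydroxy-3,3-dimethyl-6-oxocyclohexa-1,4-dien-1-yl)methyl | CCCC(=O)c1c(OCOC)c(Cc2c(OCOC)c(CC3=C(O)C(C)(C)C(O)=CC3=O)c(OCOC)c(C(=O)CCC)c2OCOC)c(OCOC)c(Cc2c(OCOC)c(CC3=C(O)C(C)(C)C(O)=CC3=O)c(OCOC)c(C(=O)CCC)c2OCOC)c1OCOC | intermediate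
24 | bis(enol butyrate) of 23, drawn acylated at the ring oxygen between the bridge-bearing carbon and the CH carbon; formed in the flask | CCCC(=O)c1c(OCOC)c(Cc2c(OCOC)c(CC3=C(O)C(C)(C)C(=O)C=C3OC(=O)CCC)c(OCOC)c(C(=O)CCC)c2OCOC)c(OCOC)c(Cc2c(OCOC)c(CC3=C(O)C(C)(C)C(=O)C=C3OC(=O)CCC)c(OCOC)c(C(=O)CCC)c2OCOC)c1OCOC | intermediate
25 | protected pentamer: each arm (5-butanoyl-2,4-dihydroxy-3,3-dimethyl-6-oxocyclohexa-1,4-dien-1-yl)methyl | CCCC(=O)c1c(OCOC)c(Cc2c(OCOC)c(CC3=C(O)C(C)(C)C(O)=C(C(=O)CCC)C3=O)c(OCOC)c(C(=O)CCC)c2OCOC)c(OCOC)c(Cc2c(OCOC)c(CC3=C(O)C(C)(C)C(O)=C(C(=O)CCC)C3=O)c(OCOC)c(C(=O)CCC)c2OCOC)c1OCOC | intermediate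
26 | CNP0188003.0, the pentamer with free phenols | CCCC(=O)C1=C(O)C(C)(C)C(O)=C(Cc2c(O)c(Cc3c(O)c(Cc4c(O)c(CC5=C(O)C(C)(C)C(O)=C(C(=O)CCC)C5=O)c(O)c(C(=O)CCC)c4O)c(O)c(C(=O)CCC)c3O)c(O)c(C(=O)CCC)c2O)C1=O | target

## Step count and least certain steps

Total: 14 steps. Longest linear sequence: 12 steps (1, 2, 4, 5, 6, 7, 8, 9, 11, 12, 13, 14).

**Step 11 (key step).** The most likely failure is a kinetic mismatch. Opening of 18 costs its vinylogous-ester stabilisation and forces one methyl group inward, so it may need temperatures at which the vinylketene is diverted by a 1,5-hydrogen shift from its cis methyl group or by dimerisation. At those temperatures the siloxyalkyne may also rearrange by 1,3-silyl migration, and the second arm may react incompletely. The fallback gives up the cycloaddition and brings the end rings in preformed; it sets out from 3 and 5 and returns at 26. Exhaustive C-methylation of 3 (MeI, NaOMe, MeOH) would give butyrylfilicinic acid F1, and aminomethylation with CH2(NMe2)2 would give its Mannich base F2. Heating 5 with a large excess of 3 would give the open trimer F3. Heating F3 with two equivalents of F2 in dioxane would form the outer bridges and give 26 directly, without protecting groups. The price is the unselective methylation and the exchange-prone bridging that the main plan avoids.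

**Step 9.** The risk is loss of chemoselectivity among five anionic sites. The peroxide may hydroxylate the ketone enolates as well as the acetylides, the enolates may be partly silylated in the quench, and the benzylic propargylic position may isomerise to the allene under excess base. The fallback masks the ketones before any oxidant is present; it sets out from 10 and returns at 23. Corey–Fuchs olefination of 10 (CBr4, PPh3, CH2Cl2, 0 °C) would give the bis(dibromoalkene) F4. Excess LiN(i-Pr)2 followed by i-Pr3SiOTf would trap the three enolates as Z silyl enol ethers and dehydrobrominate the arms, giving the tris(silyl enol ether) bis(bromoalkyne) F5. With no ketone left, bromine–lithium exchange with n-BuLi, oxidation with t-BuOOLi and silylation with i-Pr3SiOTf would give the pentasilyl bis(siloxyalkyne) F6. Annulation with 18 as in step 11 would give the pentasilyl pentamer F7. Bu4NF–AcOH and then dilute aqueous HCl would remove all five silyl groups and the ethyl enol ethers and return 23.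

**Step 12.** The risk is partial loss of methoxymethyl groups. The second hydrolysis acts on a stabilised vinylogous acid ether and may need acid strong enough to attack the aryl acetals next to the ketones, after which step 13 would acylate free phenols. The fallback makes both end-ring oxygens silyl so that fluoride alone unmasks the trione; it sets out from 18 and 14 and returns at 23. Cold dilute HCl would hydrolyse 18 to 2,2-dimethylcyclobutane-1,3-dione F8, and i-Pr3SiOTf with Et3N would give the siloxycyclobutenone F9. Annulation of 14 with F9 would give the bis(disiloxy dienone) pentamer F10, and Bu4NF–AcOH in THF would give 23 without acid.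

**Step 4.** The risk is bridge exchange. The liberated amine and the reversibility of the elimination–addition can cleave and re-form bridges, giving mixed oligomers, and the zwitterionic bis-amine 5 may be poorly soluble. The fallback swaps the roles of the partners; it sets out from 4 and 3 and returns at 7. Aminomethylation of 4 at its only open position with CH2(NMe2)2 would give the Mannich base F11, a neutral mono-amine with no free ring position. Heating two equivalents of F11 with 3 would give 7.

**Step 2.** The risk is over-allylation: geminal or double C-allylation and some O-allylation, which lowers the yield of the mono-allyl compound. The fallback reaches the same bond by rearrangement; it sets out from 3 and returns at 4. O-Allylation of the non-chelated 4-hydroxyl (allyl bromide, K2CO3, acetone) would give the allyl ether F12, and an aromatic Claisen rearrangement (PhNEt2, 190 °C) would move the allyl group to the adjacent ring carbon and give 4.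

## Further compounds

F1 | step 11 | 2-butanoyl-3,5-dihydroxy-4,4-dimethylcyclohexa-2,5-dien-1-one (butyrylfilicinic acid) | CCCC(=O)C1=C(O)C(C)(C)C(O)=CC1=O
F2 | step 11 | 2-butanoyl-6-[(dimethylamino)methyl]-3,5-dihydroxy-4,4-dimethylcyclohexa-2,5-dien-1-one | CCCC(=O)C1=C(O)C(C)(C)C(O)=C(CN(C)C)C1=O
F3 | step 11 | 1-{3,5-bis[(3-butanoyl-2,4,6-trihydroxyphenyl)methyl]-2,4,6-trihydroxyphenyl}butan-1-one (open BCD trimer) | CCCC(=O)c1c(O)c(Cc2c(O)cc(O)c(C(=O)CCC)c2O)c(O)c(Cc2c(O)cc(O)c(C(=O)CCC)c2O)c1O
F4 | step 9 | protected trimer bis(dibromoalkene): as 9 with each arm 3,3-dibromoprop-2-en-1-yl | CCCC(=O)c1c(OCOC)c(Cc2c(OCOC)c(CC=C(Br)Br)c(OCOC)c(C(=O)CCC)c2OCOC)c(OCOC)c(Cc2c(OCOC)c(CC=C(Br)Br)c(OCOC)c(C(=O)CCC)c2OCOC)c1OCOC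
F5 | step 9 | protected trimer tris(Z-triisopropylsilyl enol ether) bis(bromoalkyne): each arm 3-bromoprop-2-yn-1-yl | CC/C=C(\O[Si](C(C)C)(C(C)C)C(C)C)c1c(OCOC)c(Cc2c(OCOC)c(CC#CBr)c(OCOC)c(/C(O[Si](C(C)C)(C(C)C)C(C)C)=C/CC)c2OCOC)c(OCOC)c(Cc2c(OCOC)c(CC#CBr)c(OCOC)c(/C(O[Si](C(C)C)(C(C)C)C(C)C)=C/CC)c2OCOC)c1OCOC
F6 | step 9 | protected trimer tris(Z-triisopropylsilyl enol ether) bis(siloxyalkyne) | CC/C=C(\O[Si](C(C)C)(C(C)C)C(C)C)c1c(OCOC)c(Cc2c(OCOC)c(CC#CO[Si](C(C)C)(C(C)C)C(C)C)c(OCOC)c(/C(O[Si](C(C)C)(C(C)C)C(C)C)=C/CC)c2OCOC)c(OCOC)c(Cc2c(OCOC)c(CC#CO[Si](C(C)C)(C(C)C)C(C)C)c(OCOC)c(/C(O[Si](C(C)C)(C(C)C)C(C)C)=C/CC)c2OCOC)c1OCOC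
F7 | step 9 | protected pentamer with ethoxy siloxy dienone end rings and the three ketones as Z-triisopropylsilyl enol ethers | CC/C=C(\O[Si](C(C)C)(C(C)C)C(C)C)c1c(OCOC)c(Cc2c(OCOC)c(CC3=C(O[Si](C(C)C)(C(C)C)C(C)C)C=C(OCC)C(C)(C)C3=O)c(OCOC)c(/C(O[Si](C(C)C)(C(C)C)C(C)C)=C/CC)c2OCOC)c(OCOC)c(Cc2c(OCOC)c(CC3=C(O[Si](C(C)C)(C(C)C)C(C)C)C=C(OCC)C(C)(C)C3=O)c(OCOC)c(/C(O[Si](C(C)C)(C(C)C)C(C)C)=C/CC)c2OCOC)c1OCOC
F8 | step 12 | 2,2-dimethylcyclobutane-1,3-dione | CC1(C)C(=O)CC1=O
F9 | step 12 | 4,4-dimethyl-3-(triisopropylsiloxy)cyclobut-2-en-1-one | CC(C)[Si](OC1=CC(=O)C1(C)C)(C(C)C)C(C)C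
F10 | step 12 | protected pentamer with rings A and E as 3,5-bis(triisopropylsiloxy)-6,6-dimethylcyclohexa-2,4-dien-1-ones joined at C2 | CCCC(=O)c1c(OCOC)c(Cc2c(OCOC)c(CC3=C(O[Si](C(C)C)(C(C)C)C(C)C)C=C(O[Si](C(C)C)(C(C)C)C(C)C)C(C)(C)C3=O)c(OCOC)c(C(=O)CCC)c2OCOC)c(OCOC)c(Cc2c(OCOC)c(CC3=C(O[Si](C(C)C)(C(C)C)C(C)C)C=C(O[Si](C(C)C)(C(C)C)C(C)C)C(C)(C)C3=O)c(OCOC)c(C(=O)CCC)c2OCOC)c1OCOC
F11 | step 4 | 1-{3-[(dimethylamino)methyl]-2,4,6-trihydroxy-5-(prop-2-en-1-yl)phenyl}butan-1-one | CCCC(=O)c1c(O)c(CN(C)C)c(O)c(CC=C)c1O
F12 | step 2 | 1-[2,6-dihydroxy-4-(prop-2-en-1-yloxy)phenyl]butan-1-one | CCCC(=O)c1c(O)cc(OCC=C)cc1O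
A1 | alternative 1 | trimer core with ring C complete and rings B and D as tris(methoxymethoxy)phenyl groups | CCCC(=O)c1c(O)c(Cc2c(OCOC)cc(OCOC)cc2OCOC)c(O)c(Cc2c(OCOC)cc(OCOC)cc2OCOC)c1O
A2 | alternative 1 | 4-butanoyl-1,7-bis[2,4,6-tris(methoxymethoxy)phenyl]heptane-3,5-dione | CCCC(=O)C(C(=O)CCc1c(OCOC)cc(OCOC)cc1OCOC)C(=O)CCc1c(OCOC)cc(OCOC)cc1OCOC
A3 | alternative 2 | BCD trimer nonakis(methoxymethyl) ether with one open position on each outer ring | CCCC(=O)c1c(OCOC)cc(OCOC)c(Cc2c(OCOC)c(Cc3c(OCOC)cc(OCOC)c(C(=O)CCC)c3OCOC)c(OCOC)c(C(=O)CCC)c2OCOC)c1OCOC
A4 | alternative 2 | 1-[3,5-dibromo-2,4,6-tris(methoxymethoxy)phenyl]butan-1-one | CCCC(=O)c1c(OCOC)c(Br)c(OCOC)c(Br)c1OCOC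
A5 | alternative 2 | {[3-butanoyl-2,4,6-tris(methoxymethoxy)phenyl]methyl}zinc bromide | CCCC(=O)c1c(OCOC)cc(OCOC)c(C[Zn]Br)c1OCOC
A6 | alternative 3 | trimer core with new rings B and D as hydroxy siloxy ethoxy arenes | CCCC(=O)c1c(OCOC)c(Cc2c(O)cc(OCC)cc2O[Si](C(C)C)(C(C)C)C(C)C)c(OCOC)c(Cc2c(O)cc(OCC)cc2O[Si](C(C)C)(C(C)C)C(C)C)c1OCOC
A7 | alternative 3 | 3-ethoxycyclobut-2-en-1-one | CCOC1=CC(=O)C1
A8 | alternative 3 | 1-{2,4,6-tris(methoxymethoxy)-3,5-bis[3-(triisopropylsiloxy)prop-2-yn-1-yl]phenyl}butan-1-one | CCCC(=O)c1c(OCOC)c(CC#CO[Si](C(C)C)(C(C)C)C(C)C)c(OCOC)c(CC#CO[Si](C(C)C)(C(C)C)C(C)C)c1OCOC
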